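**Retrosynthetic overview**
- Last operations: unmask the C1 ketone from a dimethyl ketal; close the triene by a Heck coupling between a C4 vinyl carbinol and a (2E,4E)-5-bromopentadienamide that already carries the aminocyclopentenone.
- Ring C4: the vinyl group must enter cis to the oxirane (hydroxyl trans), which direct addition to the epoxy ketone does not give; a bromohydrin relay (open at C5, add, re-close) is used instead.
- Oxirane: chiral phase-transfer epoxidation of the quinone monoketal made from the 3-aminophenol anilide of the side-chain acid.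
- Key step (radical): the C4–C5 bond of the 4-methyloct-2-enoyl chain, with its stereocentre, by nickel-catalysed enantioconvergent coupling of a racemic γ-chloro enoate (from radical allylic chlorination) with butylzinc bromide.
- Ring order: the six-membered carbocycle and the cyclopentenone are bought; the oxirane is the only ring formed (step 5) and is opened and re-formed in step 6.

Assumptions: glutaconaldehyde potassium salt and 2-amino-3-hydroxycyclopent-2-en-1-one (sold as its hydrochloride) are bought; the senses of induction in steps 2 and 5 are as written, and the antipodal pybox ligand or the pseudoenantiomeric cinchonidinium salt would be used if either proved opposite.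

Step 1
Reactants: 1 methyl (2E)-pent-2-enoate
Product: 2 methyl (2E)-4-chloropent-2-enoate (racemic)
Conditions: t-BuOCl (0.9 equiv), hν (visible lamp), PhH, 20 °C
Reagents that add atoms: tert-butyl hypochlorite, CC(C)(C)OCl
Why: Radical-chain allylic chlorination (Walling type): t-BuO· abstracts the γ-hydrogen and the allyl radical takes chlorine at C4, where the alkene stays conjugated with the ester; the stereocentre is racemic, which does not matter because step 2 is enantioconvergent.

Step 2
Reactants: 2 methyl (2E)-4-chloropent-2-enoate (racemic); 3 butylzinc bromide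
Product: 4 methyl (2E,4R)-4-methyloct-2-enoate
Conditions: NiCl2(MeOCH2CH2OMe) (5 mol %), (S,S)-2,6-bis[4-(2-phenylethyl)-4,5-dihydro-1,3-oxazol-2-yl]pyridine (5.5 mol %), NaCl (4 equiv), 3 (1.6 equiv), DMF–DMA 1:1, −10 °C
Reagents that add atoms: none
Why: Nickel-catalysed enantioconvergent Negishi cross-coupling of a secondary allylic chloride (Fu type, radical): chlorine abstraction by low-valent pybox–nickel turns both enantiomers of 2 into one planar allyl radical, which is captured by the chiral butyl–nickel complex and reductively eliminates at the γ-carbon with the E-enoate retained, the ligand setting C4 as R.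

Step 3
Reactants: 4 methyl (2E,4R)-4-methyloct-2-enoate; 5 3-aminophenol
Product: 6 (2E,4R)-N-(3-hydroxyphenyl)-4-methyloct-2-enamide
Conditions: AlMe3 (3 equiv), PhMe–CH2Cl2, 0 → 45 °C; 1 M HCl work-up
Reagents that add atoms: none
Why: Weinreb aminolysis: the dimethylaluminium anilide attacks the ester carbonyl directly, so the E-alkene and the non-acidic γ-stereocentre are untouched and the phenol is recovered free on work-up.

Step 4
Reactants: 6 (2E,4R)-N-(3-hydroxyphenyl)-4-methyloct-2-enamide
Product: 7 (2E,4R)-N-(6,6-dimethoxy-3-oxocyclohexa-1,4-dien-1-yl)-4-methyloct-2-enamide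
Conditions: PhI(OAc)2 (2.2 equiv), MeOH, 0 °C
Reagents that add atoms: methanol, CO
Why: Hypervalent-iodine oxidative dearomatisation: two successive phenol oxidations with methanol capture para to the hydroxyl give the quinone monoketal whose ketal carbon lies next to the nitrogen-bearing carbon; no stereocentre is formed.

Step 5
Reactants: 7 (2E,4R)-N-(6,6-dimethoxy-3-oxocyclohexa-1,4-dien-1-yl)-4-methyloct-2-enamide
Product: 8 (2E,4R)-N-[(1S,6R)-2,2-dimethoxy-5-oxo-7-oxabicyclo[4.1.0]hept-3-en-3-yl]-4-methyloct-2-enamide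
Conditions: t-BuOOH, aq. NaOH, N-benzylcinchoninium chloride (10 mol %), PhMe, 20 °C; recrystallise
Reagents that add atoms: tert-butyl hydroperoxide, CC(C)(C)OO
Why: Weitz–Scheffer nucleophilic epoxidation under chiral phase-transfer catalysis (Wynberg conditions, precedented on the analogous carbamate): the peroxide anion adds only to the unsubstituted enone (the other is a deactivated vinylogous amide) inside the ion pair with the cinchoninium cation, which sets both oxirane carbons (1S,6R).

Step 6
Reactants: 8 (2E,4R)-N-[(1S,6R)-2,2-dimethoxy-5-oxo-7-oxabicyclo[4.1.0]hept-3-en-3-yl]-4-methyloct-2-enamide; 9 vinylmagnesium bromide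
Product: 12 (2E,4R)-N-[(1S,5R,6R)-5-ethenyl-5-hydroxy-2,2-dimethoxy-7-oxabicyclo[4.1.0]hept-3-en-3-yl]-4-methyloct-2-enamide, via bromohydrin ketone 10 (not isolated), via bromo diol 11 (not isolated)
Conditions: MgBr2·OEt2 (1.5 equiv), Et2O–CH2Cl2, −20 °C; then 9 (3.5 equiv), THF, −78 °C; H2O; then K2CO3, MeOH, 0 °C
Reagents that add atoms: none
Why: Proposed new method: MgBr2 opens the oxirane at the carbon α to the ketone with inversion, the axial C–Br then steers the Grignard reagent to the opposite face of the ketone (polar Felkin–Anh/Cornforth control as in additions to 2-halocyclohexanones, which give cis-halohydrins, helped by the magnesium alkoxide on that face), and base re-closes the oxirane from the neighbouring oxygen with a second inversion, so the vinyl group ends cis and the new hydroxyl trans to the oxirane (carbinol carbon R); closest known reactions are halide opening of α,β-epoxy ketones, Grignard addition to α-halo ketones and halohydrin ring closure.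

Step 7
Reactants: 13 potassium (1E,3E)-5-oxopenta-1,3-dien-1-olate (glutaconaldehyde potassium salt)
Product: 14 (2E,4E)-5-bromopenta-2,4-dienal
Conditions: PPh3, Br2, CH2Cl2, 0 → 20 °C
Reagents that add atoms: bromine, BrBr
Why: Deoxy-bromination of the vinylogous carboxylate with Ph3PBr2 (Duhamel procedure): O-phosphonium formation and bromide addition–elimination give the ω-bromodienal, which settles as the stable 2E,4E isomer.

Step 8
Reactants: 14 (2E,4E)-5-bromopenta-2,4-dienal
Product: 15 (2E,4E)-5-bromopenta-2,4-dienoic acid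
Conditions: NaClO2, NaH2PO4, 2-methylbut-2-ene, t-BuOH–H2O, 0 → 20 °C
Reagents that add atoms: sodium chlorite, [Na+].[O-]Cl=O
Why: Pinnick oxidation: chlorous acid oxidises only the aldehyde and the scavenger alkene removes HOCl, so the bromodiene geometry is kept.

Step 9
Reactants: 15 (2E,4E)-5-bromopenta-2,4-dienoic acid; 16 2-amino-3-hydroxycyclopent-2-en-1-one
Product: 18 (2E,4E)-5-bromo-N-(2-hydroxy-5-oxocyclopent-1-en-1-yl)penta-2,4-dienamide, via acid chloride 17 (not isolated)
Conditions: (COCl)2, DMF (cat.), CH2Cl2, 0 °C, evaporate; then 16 (liberated from its hydrochloride), Et3N, THF, 0 → 20 °C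
Reagents that add atoms: none
Why: Acid chloride amidation: the amino group of the vinylogous acid 16 is acylated in preference to the enol oxygen (any O-acyl isomer migrates to nitrogen); no stereocentre is involved.

Step 10
Reactants: 12 (2E,4R)-N-[(1S,5R,6R)-5-ethenyl-5-hydroxy-2,2-dimethoxy-7-oxabicyclo[4.1.0]hept-3-en-3-yl]-4-methyloct-2-enamide; 18 (2E,4E)-5-bromo-N-(2-hydroxy-5-oxocyclopent-1-en-1-yl)penta-2,4-dienamide
Product: 19 (2E,4R)-N-[(1S,5R,6R)-5-hydroxy-5-[(1E,3E,5E)-7-[(2-hydroxy-5-oxocyclopent-1-en-1-yl)amino]-7-oxohepta-1,3,5-trien-1-yl]-2,2-dimethoxy-7-oxabicyclo[4.1.0]hept-3-en-3-yl]-4-methyloct-2-enamide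
Conditions: Pd(OAc)2 (10 mol %), Bu4NCl, K2CO3, DMF, 40 °C, dark
Reagents that add atoms: none
Why: Mizoroki–Heck coupling under Jeffery conditions: the dienyl–palladium species adds to the unhindered terminal carbon of the vinyl group and β-hydride elimination can only occur away from the quaternary carbinol, giving the 1E alkene with the 3E,5E geometry of 18 retained and all stereocentres untouched.

Step 11
Reactants: 19 (2E,4R)-N-[(1S,5R,6R)-5-hydroxy-5-[(1E,3E,5E)-7-[(2-hydroxy-5-oxocyclopent-1-en-1-yl)amino]-7-oxohepta-1,3,5-trien-1-yl]-2,2-dimethoxy-7-oxabicyclo[4.1.0]hept-3-en-3-yl]-4-methyloct-2-enamide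
Product: 20 (2E,4R)-N-[(1S,5R,6R)-5-hydroxy-5-[(1E,3E,5E)-7-[(2-hydroxy-5-oxocyclopent-1-en-1-yl)amino]-7-oxohepta-1,3,5-trien-1-yl]-2-oxo-7-oxabicyclo[4.1.0]hept-3-en-3-yl]-4-methyloct-2-enamide (target)
Conditions: SiO2, 10% aq. oxalic acid, CH2Cl2, 20 °C
Reagents that add atoms: water, O
Why: Mild acid-catalysed ketal hydrolysis on wet silica (the closing step used for this compound class): only the dimethyl ketal ionises, restoring the ketone without opening the oxirane or ionising the tertiary allylic alcohol.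

**Compound list**
1 | methyl (2E)-pent-2-enoate | CC/C=C/C(=O)OC | starting material
2 | methyl (2E)-4-chloropent-2-enoate (racemic) | CC(Cl)/C=C/C(=O)OC | intermediate
3 | butylzinc bromide | CCCC[Zn]Br | starting material
4 | methyl (2E,4R)-4-methyloct-2-enoate | CCCC[C@@H](C)/C=C/C(=O)OC | intermediate
5 | 3-aminophenol | Nc1cccc(O)c1 | starting material
6 | (2E,4R)-N-(3-hydroxyphenyl)-4-methyloct-2-enamide | CCCC[C@@H](C)/C=C/C(=O)Nc1cccc(O)c1 | intermediate
7 | (2E,4R)-N-(6,6-dimethoxy-3-oxocyclohexa-1,4-dien-1-yl)-4-methyloct-2-enamide | CCCC[C@@H](C)/C=C/C(=O)NC1=CC(=O)C=CC1(OC)OC | intermediate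
8 | (2E,4R)-N-[(1S,6R)-2,2-dimethoxy-5-oxo-7-oxabicyclo[4.1.0]hept-3-en-3-yl]-4-methyloct-2-enamide | CCCC[C@@H](C)/C=C/C(=O)NC1=CC(=O)[C@@H]2O[C@@H]2C1(OC)OC | intermediate
9 | vinylmagnesium bromide | C=C[Mg]Br | starting material
10 | (2E,4R)-N-[(4S,5R)-4-bromo-5-hydroxy-6,6-dimethoxy-3-oxocyclohex-1-en-1-yl]-4-methyloct-2-enamide (bromohydrin ketone, formed as its magnesium alkoxide) | CCCC[C@@H](C)/C=C/C(=O)NC1=CC(=O)[C@@H](Br)[C@H](O)C1(OC)OC | intermediate
11 | (2E,4R)-N-[(3R,4S,5R)-4-bromo-3-ethenyl-3,5-dihydroxy-6,6-dimethoxycyclohex-1-en-1-yl]-4-methyloct-2-enamide (bromo diol) | CCCC[C@@H](C)/C=C/C(=O)NC1=C[C@](O)(C=C)[C@@H](Br)[C@H](O)C1(OC)OC | intermediate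
12 | (2E,4R)-N-[(1S,5R,6R)-5-ethenyl-5-hydroxy-2,2-dimethoxy-7-oxabicyclo[4.1.0]hept-3-en-3-yl]-4-methyloct-2-enamide | CCCC[C@@H](C)/C=C/C(=O)NC1=C[C@](O)(C=C)[C@@H]2O[C@@H]2C1(OC)OC | intermediate
13 | potassium (1E,3E)-5-oxopenta-1,3-dien-1-olate (glutaconaldehyde potassium salt) | [K+].[O-]/C=C/C=C/C=O | starting material
14 | (2E,4E)-5-bromopenta-2,4-dienal | O=C/C=C/C=C/Br | intermediate
15 | (2E,4E)-5-bromopenta-2,4-dienoic acid | OC(=O)/C=C/C=C/Br | intermediate
16 | 2-amino-3-hydroxycyclopent-2-en-1-one | NC1=C(O)CCC1=O | starting material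
17 | (2E,4E)-5-bromopenta-2,4-dienoyl chloride | ClC(=O)/C=C/C=C/Br | intermediate
18 | (2E,4E)-5-bromo-N-(2-hydroxy-5-oxocyclopent-1-en-1-yl)penta-2,4-dienamide | O=C(/C=C/C=C/Br)NC1=C(O)CCC1=O | intermediate
19 | (2E,4R)-N-[(1S,5R,6R)-5-hydroxy-5-[(1E,3E,5E)-7-[(2-hydroxy-5-oxocyclopent-1-en-1-yl)amino]-7-oxohepta-1,3,5-trien-1-yl]-2,2-dimethoxy-7-oxabicyclo[4.1.0]hept-3-en-3-yl]-4-methyloct-2-enamide | CCCC[C@@H](C)/C=C/C(=O)NC1=C[C@](O)(/C=C/C=C/C=C/C(=O)NC2=C(O)CCC2=O)[C@@H]2O[C@@H]2C1(OC)OC | intermediate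
20 | (2E,4R)-N-[(1S,5R,6R)-5-hydroxy-5-[(1E,3E,5E)-7-[(2-hydroxy-5-oxocyclopent-1-en-1-yl)amino]-7-oxohepta-1,3,5-trien-1-yl]-2-oxo-7-oxabicyclo[4.1.0]hept-3-en-3-yl]-4-methyloct-2-enamide | CCCC[C@@H](C)/C=C/C(=O)NC1=C[C@](O)(/C=C/C=C/C=C/C(=O)NC2=C(O)CCC2=O)[C@@H]2O[C@@H]2C1=O | target

**Count**
Total steps: 11. Longest linear sequence: 8 steps (steps 1, 2, 3, 4, 5, 6, 10, 11).

**Steps most likely to fail, each with a fallback**

Step 6. The relay can fail if the bromohydrin alkoxide re-closes before the Grignard reagent adds, which gives the epimer at the carbinol carbon. The fallback sets out from 8 and makes that epimer on purpose. Reagent 9 in THF at −78 °C adds trans to the oxirane oxygen and gives the epimeric vinyl carbinol (2E,4R)-N-[(1S,5S,6R)-5-ethenyl-5-hydroxy-2,2-dimethoxy-7-oxabicyclo[4.1.0]hept-3-en-3-yl]-4-methyloct-2-enamide F1. PhSCl and Et3N at −78 °C convert it by O-sulfenylation and [2,3]-sigmatropic (Mislow–Evans) shift into the primary allylic sulfoxide (2E,4R)-N-[(1S,6S)-2,2-dimethoxy-5-[2-(phenylsulfinyl)ethylidene]-7-oxabicyclo[4.1.0]hept-3-en-3-yl]-4-methyloct-2-enamide F2 (mixture of alkene isomers and sulfoxide epimers), in which the former carbinol carbon is trigonal. Piperidine in MeOH at 40 °C traps the reverse shift, expected to deliver oxygen to the face away from the oxirane oxygen, and the route is rejoined at 12; any epimer that re-forms is recycled.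

Step 10. The Heck coupling may suffer from the acidic enol amide of 18 and from the crowded allylic carbinol. The fallback sets out from 12. Cross-metathesis with 2-ethenyl-4,4,5,5-tetramethyl-1,3,2-dioxaborolane (second-generation Hoveyda–Grubbs catalyst RuCl2(=CH-C6H4-2-O-i-Pr)(1,3-dimesitylimidazolidin-2-ylidene), CH2Cl2, 40 °C) gives the alkenylboronate (2E,4R)-N-[(1S,5R,6R)-5-hydroxy-2,2-dimethoxy-5-[(E)-2-(4,4,5,5-tetramethyl-1,3,2-dioxaborolan-2-yl)ethenyl]-7-oxabicyclo[4.1.0]hept-3-en-3-yl]-4-methyloct-2-enamide F3. Suzuki–Miyaura coupling with 18 (Pd(PPh3)4, aq. K3PO4, THF, 20 °C) comes back to the route at 19.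

Step 4. The double oxidation of a para-unsubstituted phenol may give ortho attack or amide participation. The fallback sets out from 6. Teuber oxidation with (KSO3)2NO (aq. KH2PO4–acetone, 0 °C) gives the amidoquinone (2E,4R)-N-(3,6-dioxocyclohexa-1,4-dien-1-yl)-4-methyloct-2-enamide F4. Ketalisation under Noyori conditions (MeOSiMe3, Me3SiOTf cat., CH2Cl2, −78 °C) should take place at the carbonyl next to the nitrogen-bearing carbon, because the other carbonyl is a deactivated vinylogous amide, and comes back to the route at 7.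

Further compounds
F1 | step 6 | (2E,4R)-N-[(1S,5S,6R)-5-ethenyl-5-hydroxy-2,2-dimethoxy-7-oxabicyclo[4.1.0]hept-3-en-3-yl]-4-methyloct-2-enamide | CCCC[C@@H](C)/C=C/C(=O)NC1=C[C@@](O)(C=C)[C@@H]2O[C@@H]2C1(OC)OC
F2 | step 6 | (2E,4R)-N-[(1S,6S)-2,2-dimethoxy-5-[2-(phenylsulfinyl)ethylidene]-7-oxabicyclo[4.1.0]hept-3-en-3-yl]-4-methyloct-2-enamide | CCCC[C@@H](C)/C=C/C(=O)NC1=CC(=CCS(=O)c2ccccc2)[C@@H]3O[C@@H]3C1(OC)OC
F3 | step 10 | (2E,4R)-N-[(1S,5R,6R)-5-hydroxy-2,2-dimethoxy-5-[(E)-2-(4,4,5,5-tetramethyl-1,3,2-dioxaborolan-2-yl)ethenyl]-7-oxabicyclo[4.1.0]hept-3-en-3-yl]-4-methyloct-2-enamide | CCCC[C@@H](C)/C=C/C(=O)NC1=C[C@](O)(/C=C/B2OC(C)(C)C(C)(C)O2)[C@@H]3O[C@@H]3C1(OC)OC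
F4 | step 4 | (2E,4R)-N-(3,6-dioxocyclohexa-1,4-dien-1-yl)-4-methyloct-2-enamide | CCCC[C@@H](C)/C=C/C(=O)NC1=CC(=O)C=CC1=O
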